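Begin with a subtraction: in flask east, if each target costs one second substrate, converting half of the starting material spends 71.4% of the second-substrate charge.

| setting | east | north | flask |
|---|---|---|---|
| starting material | 22 mM | 22 mM | 22 mM |
| second substrate | 15.4 mM | 7.7 mM | 15.4 mM |
| free enzyme | 5.7 µM | 5.7 µM | 5.7 µM |
| added ligand | 3.6 µM | 3.6 µM | 3.6 µM |
| remark | the very flask that is asked about, followed so far | run made earlier |  |

| run | time / h | target / % | starting material / % |
|---|---|---|---|
| east | 6.00 | 20 | 86 |
| east | 12.0 | 22 | 76 |
| east | 20.0 | 32 | 70 |
| east | 25.0 | 34 | 68 |
| east | 30.0 | 38 | 61 |
| north | 2.00 | 4 | 96 |
| north | 6.00 | 13 | 91 |
| north | 12.0 | 15 | 82 |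
| north | 15.0 | 15 | 84 |
| north | 25.0 | 18 | 82 |

(scatter of a reading: 1.5 percentage points)

1. apparent order in second substrate when 50% of the starting material are converted (percent change of the rate of making target for one percent more second substrate charged)
2. apparent order in free enzyme when 50% of the starting material are converted (percent change of the rate of making target for one percent more free enzyme charged)

- the earlier runs were read with a standard deviation of 1.5 percentage points
- no earlier run changes the charge of free enzyme; that part of a forecast is a guess

What remains is the reserve, the fraction of the second-substrate charge still unspent at that conversion: 28.6%. At one second substrate per target, the amount spent at that conversion stays the same when you charge more, so one percent more charge raises the amount remaining by 3.50 percent. The order in second substrate is therefore this lever times the local order, meaning the percent change of rate per percent change of what remains.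

How large is the local order? A first answer comes from the target at 6.00 h, where flask east, with twice the charge of flask north, reads 20% against 13%, a local order of about 0.621. But that belongs to the early part of the runs, so go round again with the later stretches. The rate of making target in flask east from 20.0 h to 30.0 h reads 2.60 times that in flask north from 12.0 h to 25.0 h, on a remainder, at one per target, 1.80 times north's, which gives a local order of about 1.63. Those stretches gain 6 percentage points and 3 points against a scatter of 1.5 points per reading, so the figure is rough, and between the two answers I commit to a local order of one and an order near 3.50. No run varies the enzyme, so I reckon nothing for it.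

The reserve also sorts flask north: there it comes out at −42.9%, below zero, so that charge, at one per target, covers target up to 35.0% of the starting material, and 18% was read at 25.0 h. In flask east, too, second substrate, charged below the starting material, is the limiting reagent.

The forecast gives 2.5 for the order in second substrate and 1.7 for that in free enzyme, adding of the first: “Reversibility or decay could push this higher.” My figure for second substrate, 3.50, stands above it.

Flask east gives 3.2 for second substrate and 0.67 for free enzyme.

    starting material + free enzyme ⇌ first complex (K = 29.0 M⁻¹, k = 4.29 × 10⁵ M⁻¹ h⁻¹)
    first complex → loaded enzyme + first product (k = 1300 h⁻¹)
    second substrate + loaded enzyme ⇌ second complex (K = 67.7 M⁻¹, k = 4.53 × 10⁶ M⁻¹ h⁻¹)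
    second complex → free enzyme + target (k = 460 h⁻¹)
    free enzyme + added ligand ⇌ idle complex (K = 5.20 × 10⁵ M⁻¹, k = 99300 M⁻¹ h⁻¹)
    second substrate ⇌ dormant form (K = 4.35, k = 0.202 h⁻¹)

At 2.50 d flask east holds 3.43% of the second-substrate charge free and 24.7% as dormant form, and the order found equals the lever times a local order of 0.915. At that moment, counting each forward step alone, the step onto the loaded enzyme uses second substrate 110 times faster than the step into the dormant form.

The runs were generated by integration for substances that don't exist; scatter was added.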